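Readings and results are simulated from invented constants, and the scatter is random.

Early times came first at the meeting: over its first readings a run loses starting material almost linearly, so each run yields a time constant.

| flask | starting material | partner | temperature | remark | time |
|---|---|---|---|---|---|
| Tuesday's | 0.10 M | 0.24 M | −50 °C | run made earlier |  |
| Thursday's | 0.40 M | 0.24 M | −28 °C | run made earlier |  |
| elm | 0.20 M | 0.240 M |  | at −20 °C until 2.5 h, from then on at −60 °C | 12 h |
| maple | 0.20 M | 0.240 M |  | at −20 °C throughout | 20 h |

| run | time / h | product / % | starting material / % |
|---|---|---|---|
| Tuesday's | 6.00 | 0.1 | 99.7 |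
| Tuesday's | 12.0 | 3.5 | 96.5 |
| Tuesday's | 20.0 | 4.9 | 94.8 |
| Tuesday's | 25.0 | 5.9 | 94.8 |
| Tuesday's | 40.0 | 7.7 | 91.5 |
| Thursday's | 0.833 | 8.1 | 91.1 |
| Thursday's | 1.33 | 12.3 | 87.8 |
| Thursday's | 2.00 | 17.8 | 81.7 |
| Thursday's | 4.00 | 25.7 | 73.3 |
| Thursday's | 6.00 | 36.6 | 64.3 |
| Thursday's | 10.0 | 46.0 | 54.4 |

(each reading ± 1 percentage point)

* which one finishes higher in amount of product, in percent of the starting material charged ("neither" within 2 percentage points) (elm / maple / neither)
* amount of product at the end, in percent of the starting material charged, elm
* amount of product at the end, in percent of the starting material charged, maple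



Ines proposed working with the fraction of starting material left, f, and not with the product. In elm and maple the partner stands at 1.20 equivalents, so she argued that the two amounts fall nearly together and the fractional rate falls with f. The reciprocal of f, less one, then grows as t/τ. She read Thursday's at 2.00 h, with 81.7 % left, as τ = 8.93 h, and Tuesday's at 40.0 h, with 91.5 % left, as 431 h, a thin reading given the scatter.

Tom objected that the runs differ in temperature and also in starting material, so their ratio of 48.3 cannot be split. Ines replied that the partner charge does not change, and she committed to a middle assumption: fractional rate goes as the square root of starting material. That gives a factor 2.00 for concentration and leaves 24.1 for temperature, read as an activation energy of 65.8 kJ mol⁻¹. At −20 °C and 0.20 M she obtained 4.55 h: τ, the early time constant of the flask, which is also its half-life.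

At −60 °C she put τ at 1610 h, so elm's cold hours barely count and she minuted 35.7 % product for elm. Maple, with 4.39 time constants, came to 81.5 %, ahead of elm.

The forecast named maple, with 52.5 % (42 % to 63 %) for elm and 94 % (86 % to 99 %) for maple, “limited by the tail of the second-order decay”, both above Ines's figures.

The flasks give 35.4 % for elm and 83.3 % for maple, so maple finishes higher.

    starting material + partner → product, rate k1*[starting material]^1.5*[partner]^0.5 (k = 0.970 L mol⁻¹ h⁻¹, Ea = 66.0 kJ mol⁻¹)
    (constants at −20 °C)

Elm stays behind mainly because of its temperature programme: it stood at 35.2 % product after 2.50 h, at the change of temperature, and at 35.4 % after 12.0 h. The same flask held at −20 °C for its 12 h makes 73.8 %, where τ reckons 72.5 %. Maple left for 3.0 d has, by τ, 5.94 % of its starting material remaining, and the flask holds 3.8 %.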